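In a closed flask of this kind the starting material charged stands as starting material, target or over-reacted product, so the three percentages must sum to 100%; Friday's last reading sums to 101%.

common to all: gas phase 23 mM (held)

|  | starting material | remark | time |
|---|---|---|---|
| Friday's | 0.14 M | run made earlier |  |
| Monday's | 0.22 M | run made earlier |  |
| eta | 0.10 M |  | 20 h |
| theta | 0.10 M |  | 40 h |

- Friday's (time / h: target / %, starting material / %, over-reacted product / %): 1.33: 2, 99, 0; 4.00: 11, 91, 0; 6.00: 15, 83, 1; 10.0: 23, 72, 4; 15.0: 26, 63, 9; 20.0: 29, 56, 14; 25.0: 27, 48, 26
- Monday's (time / h: target / %, starting material / %, over-reacted product / %): 2.00: 5, 96, 0; 3.00: 3, 95, 0; 4.00: 10, 95, 2; 6.00: 11, 87, 0; 10.0: 17, 79, 4; 15.0: 25, 70, 6; 25.0: 26, 58, 13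

(standard deviation of a reading: 1.5 percentage points)

- the earlier runs were read with a standard deviation of 1.5 percentage points
- at the start none of the gas phase is in solution

- which of these there is most of at the end, counted by the starting material in it, eta (starting material / over-reacted product / target)
- which of these there is most of at the end, counted by the starting material in it, theta (starting material / over-reacted product / target)
- how much there is at the end of the one of these that leads, in percent of the starting material charged: eta
- how much there is at the end of the one of these that leads, in percent of the starting material charged: theta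

That balance leaves two unknowns per flask, so I made two counts, assuming that target holds one gas and over-reacted product two. The first count was the fractional rate of loss of starting material (a pseudo-first-order constant). Friday's last reading gave 0.0294 h⁻¹ and Monday's gave 0.0218 h⁻¹, which is smaller than Friday's. A power law through both gave 0.0367 h⁻¹ at 0.10 M, so I expected 48.0% of the starting material left in eta and 23.1% in theta.

The second count was the gas uptake rate, the charge times the sum of target and twice the over-reacted product, divided by the time. Of the pairs of readings taken at the same time in both runs I chose two, at 25.0 h and 15.0 h, and carried each along a straight line in charge to 0.10 M. At 25.0 h, Friday gave 4.42 mM h⁻¹ and Monday 4.58 mM h⁻¹, so the line gave 4.35 mM h⁻¹. At 15.0 h, Friday gave 4.11 mM h⁻¹ and Monday 5.43 mM h⁻¹, so the line gave 3.45 mM h⁻¹, less than the other.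

They parted, so I looked for the one that cheats. Friday's final interval ran at 6.16 mM h⁻¹, faster than its average up to 15.0 h, on a jump in over-reacted product from 14% to 26%. I distrusted that last reading and kept 3.45 mM h⁻¹.

Subtracting the converted share from the gas count, I reckoned over-reacted product at 17.0% in eta and 60.9% in theta, which then leads.

The forecast, which differs from me on theta, named starting material at 51% for eta and over-reacted product at 49% for theta, in its words “Friday's late acceleration in over-reaction nudges this up slightly”.

The flasks gave starting material at 47.3% in eta and over-reacted product at 56.1% in theta.

    gas phase ⇌ dissolved gas, rate k1*(csat - [dissolved gas]) (kL = 0.00520 min⁻¹)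
    starting material + dissolved gas ⇌ target (K = 140 M⁻¹, k = 0.100 M⁻¹ min⁻¹)
    dissolved gas + target → over-reacted product (k = 0.0880 M⁻¹ min⁻¹)
    dissolved gas → decomposed reagent (k = 3.90 × 10⁻⁴ min⁻¹)

The same count gives 3.71 mM h⁻¹ for eta and 3.34 mM h⁻¹ for theta, on either side of 3.45 mM h⁻¹. A neighbour of eta charged with 0.25 M gives 5.26 mM h⁻¹, where my line stood at 5.92 mM h⁻¹. Theta had not come to rest at its end, with starting material at 22.4% and target at 21.5%. At ten times the time its over-reacted product reaches 100%, and decomposed reagent has grown from 0.00975 M to 0.185 M.

Readings and results come from a simulation for substances that don't exist.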